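**Strategy.** In each terminal ring of perrottetin E (rings A and D) the hydroxyl carbon (C1) lies meta to the carbon that holds the CH2CH2 tether (C3). The oxygen at C3 of a 1-methoxy-3-siloxybutadiene ends up in just this 1,3-relation to the β-carbon of an alk-2-ynoate, so both rings are disconnected across C2–C3 and C4–C5. One twofold Diels–Alder/aromatisation on a diaryl ether core (rings B and C) with two CH2CH2C≡C–CO2Bn arms thus builds both phenol rings and four C–C bonds in a single operation; the ester sits at C4, para to the new hydroxyl, and is later lost as CO2. Benzyl is the only protecting group, so one hydrogenolysis precedes the final decarboxylation.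

Key step: step 6

Remark: the target is achiral, so no stereocentre has to be set; 4-(benzyloxy)-3-hydroxybenzaldehyde is taken as a catalogue compound.

**Step 1**
Reactants: 1 4-(benzyloxy)-3-hydroxybenzaldehyde; 2 4-fluorobenzaldehyde
Product: 3 4-(benzyloxy)-3-(4-formylphenoxy)benzaldehyde
Conditions: K2CO3, DMF, 120 °C, N2
Reagents that add atoms: none
Why: Nucleophilic aromatic substitution (SNAr): the phenoxide of 1 adds para to the formyl group of 2 and fluoride leaves from the Meisenheimer intermediate, while the benzyl ether and both aldehydes tolerate carbonate in DMF.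

**Step 2**
Reactants: 3 4-(benzyloxy)-3-(4-formylphenoxy)benzaldehyde
Product: 4 [4-(benzyloxy)-3-[4-(hydroxymethyl)phenoxy]phenyl]methanol
Conditions: NaBH4, THF/MeOH, 0 °C → rt
Reagents that add atoms: none
Why: Borohydride reduction of both aryl aldehydes to benzylic alcohols, which leaves the ethers untouched.

**Step 3**
Reactants: 4 [4-(benzyloxy)-3-[4-(hydroxymethyl)phenoxy]phenyl]methanol
Product: 5 1-(benzyloxy)-4-(bromomethyl)-2-[4-(bromomethyl)phenoxy]benzene
Conditions: PBr3, CH2Cl2, 0 °C
Reagents that add atoms: phosphorus tribromide BrP(Br)Br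
Why: Bromination of benzylic alcohols through their phosphite esters (SN2 by bromide), fast enough at 0 °C for the aryl benzyl ether to survive the HBr that forms.

**Step 4**
Reactants: 5 1-(benzyloxy)-4-(bromomethyl)-2-[4-(bromomethyl)phenoxy]benzene; 6 1-(trimethylsilyl)propyne
Product: 9 bis(but-3-ynyl) diaryl ether, via 3-lithio-1-(trimethylsilyl)propyne 7 (not isolated), via bis(silylbutynyl) diaryl ether 8 (not isolated)
Conditions: 6, n-BuLi, THF, −78 → −40 °C; then 5, −78 → 0 °C; then MeOH, K2CO3 (cat.), rt
Reagents that add atoms: none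
Why: Propargylic lithiation of 6 and SN2 alkylation by both benzylic bromides, the silyl group steering attack through the CH2 terminus (propargyl, not allenyl, product); methoxide in the same flask then cleaves the C(sp)–Si bonds by protodesilylation.

**Step 5**
Reactants: 9 1-(benzyloxy)-4-(but-3-yn-1-yl)-2-[4-(but-3-yn-1-yl)phenoxy]benzene
Product: 11 bis(benzyl pent-2-ynoate) diaryl ether, via dilithium bis(acetylide) 10 (not isolated)
Conditions: n-BuLi, THF, −78 °C; then ClCO2Bn, −78 → 0 °C
Reagents that add atoms: benzyl chloroformate O=C(Cl)OCc1ccccc1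
Why: Deprotonation of the terminal alkynes and C-acylation of the lithium acetylides with a chloroformate, the standard preparation of alk-2-ynoates; at −78 °C the base does not touch the benzylic or ether positions.

**Step 6**
Reactants: 11 bis(benzyl pent-2-ynoate) diaryl ether; 12 (E)-1-methoxy-3-(trimethylsilyloxy)buta-1,3-diene
Product: 14 bis(benzyl 4-hydroxybenzoate) diaryl ether, via bis(cyclohexadiene) cycloadduct 13 (not isolated)
Conditions: 12 (6 equiv), toluene, 130 °C, sealed tube; then 1 M HCl, THF, rt
Reagents that add atoms: none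
Why: In a thermal normal-electron-demand [4+2] cycloaddition the doubly oxygen-activated diene 12 adds across each ester-activated triple bond of 11 to give the cyclohexa-1,4-diene 13, and dilute acid then cleaves the silyl enol ether and eliminates methanol, so each ring aromatises to a 4-hydroxybenzoate without an oxidant. The closest known reaction type is the benzannulation of alk-2-ynoates with 1-methoxy-3-siloxybuta-1,3-dienes to 4-hydroxybenzoates. Rings A and D are each closed by an intermolecular [4+2] cycloaddition (four diene carbons plus the two alkyne carbons) that forms C2–C3 and C4–C5 when the hydroxyl carbon is C1 and the tether carbon C3, so no ring-closing cyclisation is involved. No stereocentre is set, because the two CH(OMe) carbons of 13 form without control and vanish on aromatisation. The step needs regioselectivity only, and polarity secures it: the nucleophilic CH2 terminus (C4) of the diene bonds to the electrophilic β-carbon of the ynoate, which carries the tether, so the tether ends meta and the ester para to the new hydroxyl. The two ynoate arms are electronically identical and insulated from each other, so excess diene should drive both cycloadditions, and the benzyl and diaryl ethers are inert at 130 °C.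

**Step 7**
Reactants: 14 bis(benzyl 4-hydroxybenzoate) diaryl ether
Product: 15 triphenol diacid
Conditions: H2 (1 atm), Pd/C, THF/MeOH, rt
Reagents that add atoms: none
Why: Heterogeneous hydrogenolysis of benzylic C–O bonds cleaves the aryl benzyl ether and both benzyl esters in one operation, while the diaryl ether and the arenes are not reduced at 1 atm and rt.

**Step 8**
Reactants: 15 triphenol diacid
Product: 16 perrottetin E
Conditions: Cu powder (cat.), quinoline, 200 °C, Ar
Reagents that add atoms: none
Why: Copper–quinoline protodecarboxylation of 4-hydroxybenzoic acids: the para hydroxyl allows ipso-protonation through the cyclohexadienone tautomer and the ortho alkyl group adds steric relief, so rings A and D each lose CO2.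

**Compound list**

1 | 4-(benzyloxy)-3-hydroxybenzaldehyde | O=Cc1ccc(OCc2ccccc2)c(O)c1 | starting material
2 | 4-fluorobenzaldehyde | O=Cc1ccc(F)cc1 | starting material
3 | 4-(benzyloxy)-3-(4-formylphenoxy)benzaldehyde | O=Cc1ccc(Oc2cc(C=O)ccc2OCc2ccccc2)cc1 | intermediate
4 | [4-(benzyloxy)-3-[4-(hydroxymethyl)phenoxy]phenyl]methanol | OCc1ccc(Oc2cc(CO)ccc2OCc2ccccc2)cc1 | intermediate
5 | 1-(benzyloxy)-4-(bromomethyl)-2-[4-(bromomethyl)phenoxy]benzene | BrCc1ccc(Oc2cc(CBr)ccc2OCc2ccccc2)cc1 | intermediate
6 | 1-(trimethylsilyl)propyne | CC#C[Si](C)(C)C | starting material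
7 | 3-lithio-1-(trimethylsilyl)propyne (not isolated) | [Li]CC#C[Si](C)(C)C | intermediate
8 | 1-(benzyloxy)-4-[4-(trimethylsilyl)but-3-yn-1-yl]-2-[4-[4-(trimethylsilyl)but-3-yn-1-yl]phenoxy]benzene (not isolated) | C[Si](C)(C)C#CCCc1ccc(Oc2cc(CCC#C[Si](C)(C)C)ccc2OCc2ccccc2)cc1 | intermediate
9 | 1-(benzyloxy)-4-(but-3-yn-1-yl)-2-[4-(but-3-yn-1-yl)phenoxy]benzene | C#CCCc1ccc(Oc2cc(CCC#C)ccc2OCc2ccccc2)cc1 | intermediate
10 | dilithium bis(acetylide) of 9, both terminal C–H replaced by C–Li (not isolated) | [Li]C#CCCc1ccc(Oc2cc(CCC#C[Li])ccc2OCc2ccccc2)cc1 | intermediate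
11 | benzyl 5-[4-(benzyloxy)-3-[4-[5-(benzyloxy)-5-oxopent-3-yn-1-yl]phenoxy]phenyl]pent-2-ynoate (rings B and C each carry a CH2CH2C≡C–CO2Bn arm) | O=C(OCc1ccccc1)C#CCCc1ccc(Oc2cc(CCC#CC(=O)OCc3ccccc3)ccc2OCc2ccccc2)cc1 | intermediate
12 | (E)-1-methoxy-3-(trimethylsilyloxy)buta-1,3-diene | CO/C=C/C(=C)O[Si](C)(C)C | starting material
13 | twofold cycloadduct: each arm ends in a 6-methoxy-4-(trimethylsilyloxy)cyclohexa-1,4-diene with CO2Bn at C1 and the CH2CH2 tether at C2; stereoisomer mixture at the two C6 carbons (not isolated) | O=C(OCc1ccccc1)C1=C(CCc2ccc(Oc3cc(CCC4=C(C(=O)OCc5ccccc5)C(OC)C=C(O[Si](C)(C)C)C4)ccc3OCc3ccccc3)cc2)CC(O[Si](C)(C)C)=CC1OC | intermediate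
14 | benzyl 2-[2-[4-[2-(benzyloxy)-5-[2-[2-(benzyloxycarbonyl)-5-hydroxyphenyl]ethyl]phenoxy]phenyl]ethyl]-4-hydroxybenzoate | O=C(OCc1ccccc1)c1ccc(O)cc1CCc1ccc(Oc2cc(CCc3cc(O)ccc3C(=O)OCc3ccccc3)ccc2OCc2ccccc2)cc1 | intermediate
15 | 2-[2-[4-[5-[2-(2-carboxy-5-hydroxyphenyl)ethyl]-2-hydroxyphenoxy]phenyl]ethyl]-4-hydroxybenzoic acid | OC(=O)c1ccc(O)cc1CCc1ccc(Oc2cc(CCc3cc(O)ccc3C(=O)O)ccc2O)cc1 | intermediate
16 | perrottetin E, 4-[2-(3-hydroxyphenyl)ethyl]-2-[4-[2-(3-hydroxyphenyl)ethyl]phenoxy]phenol | Oc1cccc(CCc2ccc(Oc3cc(CCc4cccc(O)c4)ccc3O)cc2)c1 | target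

**Totals.** 8 steps; longest linear sequence 8 steps (1 → 16).

**Steps most likely to fail**

Step 6. The β-alkylated, singly activated alkyne may react so slowly that the diene oligomerises or loses its silyl group before the second arm has reacted, which would stall the sequence at mono-annulated material. The fallback replaces cycloaddition by olefination and sets out from dibromide 5. Heating 5 with PPh3 in toluene should give the bis(triphenylphosphonium) dibromide F1. A twofold Wittig reaction with 3-(benzyloxy)benzaldehyde (K2CO3, 18-crown-6, CH2Cl2, reflux) should give the tris(benzyl ether) bis(stilbene) F2 as an E/Z mixture. Hydrogenation (H2, Pd/C, THF/MeOH) saturates both alkenes and cleaves the three benzyl ethers, so the fallback comes back to the route at the target 16.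

Step 8. Oxidative coupling or charring of the free ring C phenol in hot quinoline over copper, or stalling after loss of the first CO2, may erode the last step. The fallback moves the thermolysis off the unprotected triphenol and off the final position, and sets out from 14. Aqueous NaOH in MeOH at reflux should hydrolyse both benzyl esters and leave the ring C benzyl ether, giving the O-benzyl diacid F3. Cu powder in quinoline at 200 °C should decarboxylate it to ring C O-benzyl perrottetin E F4. Hydrogenolysis (H2, Pd/C) then comes back to the route at 16.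

Step 4. Halogen–lithium exchange and electron transfer at the very reactive alkoxy-substituted benzylic bromides (Wurtz-type homocoupling), attack of the ambident anion through its allenyl terminus, or incomplete twofold alkylation may lower the throughput. The fallback uses a softer two-carbon nucleophile followed by one-carbon homologation, and sets out from 5. The lithium enolate of tert-butyl acetate (LiN(iPr)2, THF, −78 °C) should alkylate both bromides to the bis(tert-butyl propanoate) F5. Partial reduction with i-Bu2AlH in toluene at −78 °C should give the bis(propanal) F6. Ohira–Bestmann homologation (dimethyl (1-diazo-2-oxopropyl)phosphonate, K2CO3, MeOH, rt) converts both aldehydes to terminal alkynes and comes back to the route at 9.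

**Further compounds**

F1 | step 6 | [4-(benzyloxy)-3-[4-[(triphenylphosphonio)methyl]phenoxy]benzyl]triphenylphosphonium dibromide | [Br-].[Br-].c1ccc(cc1)[P+](Cc1ccc(Oc2cc(C[P+](c3ccccc3)(c3ccccc3)c3ccccc3)ccc2OCc2ccccc2)cc1)(c1ccccc1)c1ccccc1
F2 | step 6 | 1-(benzyloxy)-4-[2-[3-(benzyloxy)phenyl]ethenyl]-2-[4-[2-[3-(benzyloxy)phenyl]ethenyl]phenoxy]benzene, E/Z mixture | C(=Cc1cccc(OCc2ccccc2)c1)c1ccc(Oc2cc(C=Cc3cccc(OCc4ccccc4)c3)ccc2OCc2ccccc2)cc1
F3 | step 8 | 2-[2-[4-[2-(benzyloxy)-5-[2-(2-carboxy-5-hydroxyphenyl)ethyl]phenoxy]phenyl]ethyl]-4-hydroxybenzoic acid | OC(=O)c1ccc(O)cc1CCc1ccc(Oc2cc(CCc3cc(O)ccc3C(=O)O)ccc2OCc2ccccc2)cc1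
F4 | step 8 | 3-[2-[4-[2-(benzyloxy)-5-[2-(3-hydroxyphenyl)ethyl]phenoxy]phenyl]ethyl]phenol | Oc1cccc(CCc2ccc(Oc3cc(CCc4cccc(O)c4)ccc3OCc3ccccc3)cc2)c1
F5 | step 4 | tert-butyl 3-[4-[2-(benzyloxy)-5-(3-tert-butoxy-3-oxopropyl)phenoxy]phenyl]propanoate | CC(C)(C)OC(=O)CCc1ccc(Oc2cc(CCC(=O)OC(C)(C)C)ccc2OCc2ccccc2)cc1
F6 | step 4 | 3-[4-[2-(benzyloxy)-5-(3-oxopropyl)phenoxy]phenyl]propanal | O=CCCc1ccc(Oc2cc(CCC=O)ccc2OCc2ccccc2)cc1
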